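**Retrosynthetic overview**
1. Target 8 ⇒ bis(3,4-dihydroxyphenyl)methane 7: all six C–Br bonds are made last by exhaustive electrophilic bromination, since every free ring position is ortho/para to an OH. 7 ⇒ tetramethyl ether 5 by O-demethylation in the same flask.
2. 5 ⇒ veratraldehyde 1 + 4-bromoveratrole 3: the ArCH2–Ar bond joins the aldehyde carbon of 1, polarity-reversed as its N–H hydrazone 4 (a benzyl-carbanion equivalent), to the C–Br carbon of 3 under Ni catalysis; N2 is lost and the CH2 link forms directly.
3. No ring is formed: both benzene rings are bought intact, and there is no stereocentre to set.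

Assumption: the target is achiral (no stereocentre, mirror-symmetric), so "single enantiomer" asks for nothing beyond the constitution.

**Route**

Step 1
Reactants: 1 3,4-dimethoxybenzaldehyde (veratraldehyde); 2 hydrazine monohydrate; 3 4-bromo-1,2-dimethoxybenzene (4-bromoveratrole)
Product: 5 bis(3,4-dimethoxyphenyl)methane, via veratraldehyde hydrazone 4 (not isolated)
Conditions: 1 (1.5 equiv), N2H4·H2O (1.8 equiv), THF, rt, 1 h; then 3 (1.0 equiv), Ni(cod)2 (10 mol%), PMe3 (20 mol%), K3PO4 (2 equiv), DBU (20 mol%), 4 Å MS, THF, 60 °C, Ar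
Reagents that add atoms: none
Why: Carbonyl umpolung through the N–H hydrazone (nickel-catalysed Wolff–Kishner-type cross-coupling): condensation turns the electrophilic aldehyde carbon of 1 into a benzyl-carbanion equivalent, Ni(0) inserts into the C–Br bond of 3, C–C reductive elimination from the aryl-Ni hydrazonide gives ArCH(Ar')–N=NH, and base-triggered loss of N2 leaves the CH2 bridge at the correct oxidation level; no stereocentre is created.

Step 2
Reactants: 5 bis(3,4-dimethoxyphenyl)methane
Product: 8 bis(2,3,6-tribromo-4,5-dihydroxyphenyl)methane, via cyclic bis(bromoboronate) 6 (not isolated), via bis(3,4-dihydroxyphenyl)methane 7 (not isolated)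
Conditions: BBr3 (5 equiv), CH2Cl2, −78 °C → rt; MeOH, 0 °C, evaporate (×3, same flask); then Br2 (6.2 equiv), AcOH, 15–25 °C, dark; aq. NaHSO3, filter
Reagents that add atoms: bromine, BrBr (boron tribromide, BrB(Br)Br, puts B and Br into intermediate 6 only; none of its atoms remain in 8)
Why: Lewis-acid O-demethylation with BBr3 (each veratrole unit becomes a cyclic aryl bromoboronate with loss of MeBr, and methanolysis frees the catechol while boron leaves as volatile B(OMe)3) is followed by electrophilic aromatic bromination in which the two OH groups activate all three remaining positions of each ring (2, 5 and 6), as in catechol → tetrabromocatechol, so six bromines enter with no regiochemical choice; no stereocentre is created.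

**Compound list**
1 | 3,4-dimethoxybenzaldehyde (veratraldehyde) | COc1ccc(C=O)cc1OC | starting material
2 | hydrazine monohydrate | NN.O | starting material
3 | 4-bromo-1,2-dimethoxybenzene (4-bromoveratrole) | COc1ccc(Br)cc1OC | starting material
4 | (E)-(3,4-dimethoxybenzylidene)hydrazine (veratraldehyde hydrazone) | COc1ccc(/C=N/N)cc1OC | intermediate
5 | bis(3,4-dimethoxyphenyl)methane | COc1ccc(Cc2ccc(OC)c(OC)c2)cc1OC | intermediate
6 | bis(2-bromo-1,3,2-benzodioxaborol-5-yl)methane (cyclic bis(bromoboronate)) | BrB1Oc2ccc(Cc3ccc4OB(Br)Oc4c3)cc2O1 | intermediate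
7 | bis(3,4-dihydroxyphenyl)methane | Oc1ccc(Cc2ccc(O)c(O)c2)cc1O | intermediate
8 | bis(2,3,6-tribromo-4,5-dihydroxyphenyl)methane [5,5'-methylenebis(3,4,6-tribromobenzene-1,2-diol)] | Oc1c(O)c(Br)c(Cc2c(Br)c(O)c(O)c(Br)c2Br)c(Br)c1Br | target

**Step count and risk**
Total step count: 2 (one isolated intermediate, 5). Longest linear sequence: 2.

The route has only two steps, so the three most failure-prone operations are ranked; the second and third are the two stages of step 2.

1. Step 1, the Ni/hydrazone coupling. The electron-rich bromide 3 adds slowly to Ni(0), and 4 can be diverted to 3,4-dimethoxytoluene (plain Wolff–Kishner reduction), to the azine, or to an N-aryl hydrazone; 3 can also be hydrodebrominated. The fallback sets out from 1 (with 3) and comes back at 5, using a dithiane acyl-anion equivalent instead. 1 is condensed with propane-1,3-dithiol (BF3·OEt2, CH2Cl2, rt) to 2-(3,4-dimethoxyphenyl)-1,3-dithiane F1. F1 is arylated with 3 by palladium-catalysed deprotonative cross-coupling ([Pd(allyl)Cl]2/NiXantphos, KOtBu, CPME, rt) to 2,2-bis(3,4-dimethoxyphenyl)-1,3-dithiane F2. Raney nickel (EtOH, reflux) desulfurises F2 to 5.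

2. Step 2, bromination stage. The free bis-catechol 7 can be oxidised to o-quinones, can suffer ipso-bromodealkylation at the carbon para to OH (cleaving the diarylmethane), or can be brominated at the benzylic position through a quinone methide if Br2 is in excess; the third bromine per ring may also be slow. The fallback sets out from 5 and comes back at 8, brominating at the ether stage where neither quinone nor quinone-methide chemistry is possible. 5 is treated with Br2 (7 equiv) and catalytic Fe powder (CH2Cl2, reflux, dark) to give bis(2,3,6-tribromo-4,5-dimethoxyphenyl)methane F3. BBr3 (CH2Cl2, −78 °C → rt) converts F3 into bis(2,4,6,7-tetrabromo-1,3,2-benzodioxaborol-5-yl)methane F4, which aqueous work-up hydrolyses to 8.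

3. Step 2, demethylation stage. BBr3 may cause transbenzylation or C–C scission of the very electron-rich 5, and crude 7 may air-oxidise during evaporation or carry boron residues into the bromination. The fallback sets out from 5 and comes back at 8, using one bromine per ring as a deactivating group before the ethers are cleaved. 5 is dibrominated at the fast positions para to the 3-OMe groups (Br2, 2.1 equiv, AcOH, 15 °C) to bis(2-bromo-4,5-dimethoxyphenyl)methane F5. BBr3 (CH2Cl2, −78 °C → rt) gives bis(2,6-dibromo-1,3,2-benzodioxaborol-5-yl)methane F6, and aqueous work-up delivers isolable, much less oxidisable bis(2-bromo-4,5-dihydroxyphenyl)methane F7. Br2 (4.1 equiv, AcOH, rt, dark) then completes the bromination to 8.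

**Further compounds**
F1 | step 1 | 2-(3,4-dimethoxyphenyl)-1,3-dithiane | COc1ccc(C2SCCCS2)cc1OC
F2 | step 1 | 2,2-bis(3,4-dimethoxyphenyl)-1,3-dithiane | COc1ccc(C2(c3ccc(OC)c(OC)c3)SCCCS2)cc1OC
F3 | step 2 | bis(2,3,6-tribromo-4,5-dimethoxyphenyl)methane | COc1c(OC)c(Br)c(Cc2c(Br)c(OC)c(OC)c(Br)c2Br)c(Br)c1Br
F4 | step 2 | bis(2,4,6,7-tetrabromo-1,3,2-benzodioxaborol-5-yl)methane | BrB1Oc2c(Br)c(Br)c(Cc3c(Br)c(Br)c4OB(Br)Oc4c3Br)c(Br)c2O1
F5 | step 2 | bis(2-bromo-4,5-dimethoxyphenyl)methane | COc1cc(Br)c(Cc2cc(OC)c(OC)cc2Br)cc1OC
F6 | step 2 | bis(2,6-dibromo-1,3,2-benzodioxaborol-5-yl)methane | BrB1Oc2cc(Br)c(Cc3cc4OB(Br)Oc4cc3Br)cc2O1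
F7 | step 2 | bis(2-bromo-4,5-dihydroxyphenyl)methane | Oc1cc(Br)c(Cc2cc(O)c(O)cc2Br)cc1O
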